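The chalcone is cut between the ketone carbon and the alpha carbon of the enone, which turns it into an aldehyde C–H bond plus a terminal alkyne. The key step exploits the C2' hydroxyl of ring A (the 2,4-dihydroxyphenyl ring), ortho to the carbonyl carbon. As a rhodium phenoxide it directs C–H activation of 2,4-dihydroxybenzaldehyde and locks the acyl rhodium hydride in a five-membered chelate. Syn addition across 4-ethynyl-2-methoxy-6-prenylphenol then forms the C(=O)–C(alpha) bond, sets the E alkene and gives abyssinone D directly, without protecting groups or by-products. The alkyne precursor, a ring B phenylacetylene with no carbonyl group, comes from 5-iodovanillin in two steps.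

Key step: step 3

Remark: ring A is the 2,4-dihydroxyphenyl ring (primed numbers, C1' bears the carbonyl group). Ring B is the 4-hydroxy-3-methoxy-5-prenylphenyl ring, and prenyl means 3-methylbut-2-en-1-yl. Compounds 1, 2 and 6 and the Ohira–Bestmann reagent are assumed to be commercially available.

Step 1
Reactants: 1 5-iodovanillin; 2 prenylboronic acid pinacol ester
Product: 3 5-prenylvanillin (4-hydroxy-3-methoxy-5-(3-methylbut-2-en-1-yl)benzaldehyde)
Conditions: PdCl2(dppf) (5 mol%), K2CO3 (3 equiv), 2 (1.5 equiv), 1,4-dioxane/H2O, 80 °C, Ar
Reagents that add atoms: none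
Why: Suzuki–Miyaura coupling of an aryl iodide with an allylic boronate, in which the weak C–I bond adds to zerovalent palladium even in the phenoxide form of 1 and the chelating dppf keeps the allyl ligand as the less hindered primary sigma-prenyl species, so that reductive elimination should give the linear prenyl arene and leave the aldehyde untouched.

Step 2
Reactants: 3 5-prenylvanillin
Product: 5 4-ethynyl-2-methoxy-6-(3-methylbut-2-en-1-yl)phenol, via diazoalkene 4 (not isolated)
Conditions: dimethyl (1-diazo-2-oxopropyl)phosphonate (2 equiv), K2CO3 (4 equiv), MeOH, 0 °C to rt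
Reagents that add atoms: dimethyl (1-diazo-2-oxopropyl)phosphonate (Ohira–Bestmann reagent), COP(=O)(OC)C(=[N+]=[N-])C(C)=O
Why: Seyferth–Gilbert homologation in its Ohira–Bestmann form, in which methanolysis of the reagent releases the dimethyl diazomethylphosphonate anion, this anion olefinates the non-enolisable aryl aldehyde to diazoalkene 4, and loss of nitrogen with a 1,2-hydride shift should give the terminal alkyne, the excess of reagent making up for the lower electrophilicity of the phenoxide form of 3 and the prenyl alkene staying untouched.

Step 3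
Reactants: 5 4-ethynyl-2-methoxy-6-prenylphenol; 6 2,4-dihydroxybenzaldehyde
Product: 7 abyssinone D ((E)-1-(2,4-dihydroxyphenyl)-3-[4-hydroxy-3-methoxy-5-(3-methylbut-2-en-1-yl)phenyl]prop-2-en-1-one)
Conditions: [RhCl(cod)]2 (2.5 mol%), 1,1'-bis(diphenylphosphino)ferrocene (dppf, 5 mol%), Na2CO3 (10 mol%), 6 (1.5 equiv), 1,4-dioxane, 90 °C, slow addition of 5, Ar
Reagents that add atoms: none
Why: Catalytic Na2CO3 turns the C2' hydroxyl of 6 into a phenoxide of monovalent rhodium, the neighbouring formyl C–H bond adds oxidatively, and the resulting acyl hydride of trivalent rhodium is held in a five-membered O–Rh–C(acyl) chelate that blocks decarbonylation. Alkyne 5 then inserts into the Rh–H bond in a syn fashion with rhodium at the unhindered terminal carbon, and C–C reductive elimination joins that carbon to the acyl carbon and returns the catalyst. The closest known reaction type is the chelation-assisted rhodium-catalysed intermolecular hydroacylation of internal and terminal alkynes with salicylaldehydes, which gives 2-alkenoylphenols. No ring of the product is closed and no stereocentre is formed; the E geometry follows from syn hydrometalation and reductive elimination with retention. The step needs linear over branched regioselectivity, secured by the steric contrast between the terminal C–H end and the aryl-bearing carbon of 5 facing the bulky dppf-bound chelate, and chemoselectivity for the alkyne over the trisubstituted prenyl alkene, which is too hindered to insert; only the C2' hydroxyl can chelate, so the C4' and ring B hydroxyls bind reversibly and stay spectators. Slow addition of 5 to an excess of 6 keeps the alkyne concentration low and should hold back alkyne oligomerisation, and every atom of both partners ends up in 7.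

Compound list
1 | 5-iodovanillin (4-hydroxy-3-iodo-5-methoxybenzaldehyde) | COc1cc(C=O)cc(I)c1O | starting material
2 | prenylboronic acid pinacol ester (4,4,5,5-tetramethyl-2-(3-methylbut-2-en-1-yl)-1,3,2-dioxaborolane) | CC(C)=CCB1OC(C)(C)C(C)(C)O1 | starting material
3 | 5-prenylvanillin (4-hydroxy-3-methoxy-5-(3-methylbut-2-en-1-yl)benzaldehyde) | COc1cc(C=O)cc(CC=C(C)C)c1O | intermediate
4 | diazoalkene, 4-(2-diazoethenyl)-2-methoxy-6-(3-methylbut-2-en-1-yl)phenol (not isolated) | COc1cc(C=C=[N+]=[N-])cc(CC=C(C)C)c1O | intermediate
5 | 4-ethynyl-2-methoxy-6-(3-methylbut-2-en-1-yl)phenol | COc1cc(C#C)cc(CC=C(C)C)c1O | intermediate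
6 | 2,4-dihydroxybenzaldehyde | O=Cc1ccc(O)cc1O | starting material
7 | abyssinone D, (E)-enone | COc1cc(/C=C/C(=O)c2ccc(O)cc2O)cc(CC=C(C)C)c1O | target

Total step count: 3
Longest linear sequence: 3 steps (1 to 3 to 5 to 7)

Steps most likely to fail

1. Step 3 (key step).
- What may go wrong: rhodium-initiated oligomerisation of the electron-rich aryl alkyne, insertion with the reverse regiochemistry, or base-induced oxa-Michael closure of the enone after the coupling.
- Fallback: the same bond is made by polar chemistry. The fallback sets out from 5 and 6 and comes back at 7. With MOMCl and iPr2NEt in CH2Cl2, 5 is converted into its methoxymethyl ether F1 and 6 into 2,4-bis(methoxymethoxy)benzaldehyde F2. The lithium acetylide of F1 (n-BuLi, THF, −78 °C) should add to F2 to give the racemic propargylic alcohol F3. Hydroxyl-directed trans-hydroalumination with NaAlH2(OCH2CH2OMe)2 in THF should give the racemic (E)-allylic alcohol F4. MnO2 in CH2Cl2 should oxidise it to the tris(methoxymethyl) chalcone F5. HCl in MeOH at 40 °C should then remove the three acetals and give 7.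

2. Step 2.
- What may go wrong: slow addition of the diazophosphonate anion to the formyl group. K2CO3 in MeOH deprotonates the para hydroxyl, and the phenoxide drains the electrophilicity of the aldehyde while the reagent decays.
- Fallback: a Corey–Fuchs sequence on the masked phenol. The fallback sets out from 3 and comes back at 5. Silylation (TBSCl, imidazole, DMF) should give the tert-butyldimethylsilyl ether F6. Ramirez olefination (CBr4, PPh3, CH2Cl2, 0 °C) should give the 1,1-dibromoalkene F7. n-BuLi (THF, −78 °C, bromine–lithium exchange and Fritsch–Buttenberg–Wiechell shift) should give the silyl-protected alkyne F8. TBAF (THF, 0 °C) should free the phenol and give 5.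

3. Step 1.
- What may go wrong: transfer of the prenyl group through its tertiary terminus (gamma attack), and protodeboronation of the allylic boronate before transmetalation.
- Fallback: the trisubstituted alkene is built after the coupling. The fallback sets out from 1 and comes back at 3. Compound 1 is coupled with allylboronic acid pinacol ester (PdCl2(dppf), K2CO3, 1,4-dioxane/H2O), where both allyl termini lead to the same product, to give 5-allylvanillin F9. Cross metathesis with an excess of 2-methylbut-2-ene (second-generation Grubbs catalyst, CH2Cl2, 40 °C) should then give 3.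

Further compounds
F1 | step 3 | 5-ethynyl-1-methoxy-2-(methoxymethoxy)-3-(3-methylbut-2-en-1-yl)benzene | COCOc1c(OC)cc(C#C)cc1CC=C(C)C
F2 | step 3 | 2,4-bis(methoxymethoxy)benzaldehyde | COCOc1ccc(C=O)c(OCOC)c1
F3 | step 3 | racemic 1-[2,4-bis(methoxymethoxy)phenyl]-3-[3-methoxy-4-(methoxymethoxy)-5-(3-methylbut-2-en-1-yl)phenyl]prop-2-yn-1-ol | COCOc1ccc(C(O)C#Cc2cc(OC)c(OCOC)c(CC=C(C)C)c2)c(OCOC)c1
F4 | step 3 | racemic (E)-1-[2,4-bis(methoxymethoxy)phenyl]-3-[3-methoxy-4-(methoxymethoxy)-5-(3-methylbut-2-en-1-yl)phenyl]prop-2-en-1-ol | COCOc1ccc(C(O)/C=C/c2cc(OC)c(OCOC)c(CC=C(C)C)c2)c(OCOC)c1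
F5 | step 3 | tris(methoxymethyl) ether of abyssinone D, (E)-enone | COCOc1ccc(C(=O)/C=C/c2cc(OC)c(OCOC)c(CC=C(C)C)c2)c(OCOC)c1
F6 | step 2 | 4-(tert-butyldimethylsilyloxy)-3-methoxy-5-(3-methylbut-2-en-1-yl)benzaldehyde | COc1cc(C=O)cc(CC=C(C)C)c1O[Si](C)(C)C(C)(C)C
F7 | step 2 | tert-butyl[4-(2,2-dibromoethenyl)-2-methoxy-6-(3-methylbut-2-en-1-yl)phenoxy]dimethylsilane | COc1cc(C=C(Br)Br)cc(CC=C(C)C)c1O[Si](C)(C)C(C)(C)C
F8 | step 2 | tert-butyl[4-ethynyl-2-methoxy-6-(3-methylbut-2-en-1-yl)phenoxy]dimethylsilane | COc1cc(C#C)cc(CC=C(C)C)c1O[Si](C)(C)C(C)(C)C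
F9 | step 1 | 5-allylvanillin (4-hydroxy-3-methoxy-5-(prop-2-en-1-yl)benzaldehyde) | COc1cc(C=O)cc(CC=C)c1O
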